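**Assumption:** (R)-but-3-en-2-ol (≥98% ee) is bought as an enantiopure C4 building block. Its carbinol centre is the only purchased stereocentre and is relayed to C8', then C8, then C7.

## Retrosynthetic overview

1. Target 13 ⇐ debenzylation of 12; the tetrahydrofuran (O–C7 bond) is closed last by acid-mediated cyclodehydration of triol 11, which sets 7,8-trans.
2. Triol 11 ⇐ LiAlH4 reduction of trans-lactone 10 ⇐ anti-selective aldol of (R)-β-benzyl-γ-butyrolactone 8 with aldehyde 9 (C7–C8 bond; C8 controlled by C8').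
3. Lactone 8 ⇐ ozonolysis/reduction of ester 7 ⇐ Johnson–Claisen [3,3] rearrangement of allylic alcohol 5, which forms the C8–C8' bond with 1,3-chirality transfer.
4. Alcohol 5 ⇐ cross-metathesis of (R)-but-3-en-2-ol (4) with O-benzyl methoxyeugenol (3).
5. Ring order: a temporary γ-lactone first, then the tetrahydrofuran.

## Route

**Step 1**
Reactants: 1, 4-allyl-2,6-dimethoxyphenol; 2, benzyl bromide
Product: 3, 5-allyl-2-(benzyloxy)-1,3-dimethoxybenzene
Conditions: BnBr (1.2 equiv), K2CO3, DMF, rt
Reagents that add atoms: benzyl bromide (2), BrCc1ccccc1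
Why: Williamson etherification masks the phenol for the ozonolysis, enolate and hydride steps; mild base at rt leaves the allyl group unisomerised.

**Step 2**
Reactants: 3 (2 equiv); 4, (R)-but-3-en-2-ol
Product: 5, (2R,3E)-5-[4-(benzyloxy)-3,5-dimethoxyphenyl]pent-3-en-2-ol
Conditions: Hoveyda–Grubbs II (5 mol%), 1,4-benzoquinone (10 mol%), CH2Cl2, 40 °C; AgNO3–SiO2 chromatography to remove any Z isomer
Reagents that add atoms: none (both partners are listed as reactants)
Why: Olefin cross-metathesis of an allylarene with a secondary allylic alcohol is E-selective under thermodynamic control, and the carbinol stereocentre is not touched, so (R) is retained.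

**Step 3**
Reactants: 5; 6, triethyl orthoacetate
Product: 7, ethyl (3R,4E)-3-[4-(benzyloxy)-3,5-dimethoxybenzyl]hex-4-enoate
Conditions: MeC(OEt)3 (7 equiv), EtCO2H (0.1 equiv), 140 °C, EtOH distilled off
Reagents that add atoms: triethyl orthoacetate (6), CC(OCC)(OCC)OCC
Why: Johnson–Claisen [3,3]-sigmatropic rearrangement through a chair transition state with the carbinol methyl equatorial; the C–O bond is traded suprafacially for the C8–C8' bond, so (R,E)-5 gives the (R) centre and an E-propenyl group.

**Step 4**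
Reactants: 7
Product: 8, (R)-4-[4-(benzyloxy)-3,5-dimethoxybenzyl]dihydrofuran-2(3H)-one
Conditions: O3, CH2Cl2/MeOH 4:1, Sudan Red 7B indicator, −78 °C; then NaBH4, −78 → 0 °C; then 1 M HCl, rt
Reagents that add atoms: ozone, [O-][O+]=O (supplies the ring oxygen)
Why: Ozonolysis cleaves the only alkene (acetaldehyde is lost), cold in-situ borohydride reduction gives the γ-hydroxy ester before the α-stereocentre can epimerise, and acid closes the lactone.

**Step 5**
Reactants: 8; 9, 4-(benzyloxy)-3,5-dimethoxybenzaldehyde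
Product: 10, (3S,4R)-3-{[4-(benzyloxy)-3,5-dimethoxyphenyl](hydroxy)methyl}-4-[4-(benzyloxy)-3,5-dimethoxybenzyl]dihydrofuran-2(3H)-one (3,4-trans; epimeric mixture at the carbinol carbon)
Conditions: LiHMDS (1.1 equiv), THF, −78 °C; then 9, −78 °C; AcOH quench at −78 °C
Reagents that add atoms: none beyond reactant 9, O=Cc1cc(OC)c(OCc2ccccc2)c(OC)c1
Why: Lactone-enolate aldol addition occurs on the face anti to the β-benzyl group, setting C8 trans to C8'; the C7 configuration is irrelevant because it is reset in step 7.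

**Step 6**
Reactants: 10
Product: 11, (2R,3R)-2-{[4-(benzyloxy)-3,5-dimethoxyphenyl](hydroxy)methyl}-3-[4-(benzyloxy)-3,5-dimethoxybenzyl]butane-1,4-diol (carbinol epimers)
Conditions: LiAlH4, THF, 0 °C → rt; Rochelle salt work-up
Reagents that add atoms: none
Why: Hydride reduction of the lactone to the 1,4-diol leaves both ring stereocentres and the benzyl ethers untouched.

**Step 7**
Reactants: 11
Product: 12, {(2S,3R,4R)-2-[4-(benzyloxy)-3,5-dimethoxyphenyl]-4-[4-(benzyloxy)-3,5-dimethoxybenzyl]tetrahydrofuran-3-yl}methanol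
Conditions: p-TsOH·H2O (10 mol%), CH2Cl2, 0 °C → rt; NaHCO3 quench as soon as 11 is consumed
Reagents that add atoms: none
Why: SN1 cyclodehydration: the benzylic cation from either C7 epimer is captured 5-exo by the C9' hydroxyl (the C9 hydroxyl could only give an oxetane), with the aryl group ending anti to the cis CH2OH/benzyl pair, which gives 7S.

**Step 8**
Reactants: 12
Product: 13, (+)-(7S,8R,8'R)-5,5'-dimethoxylariciresinol
Conditions: H2 (1 atm), 10% Pd/C, EtOAc, rt; stop at full conversion
Reagents that add atoms: none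
Why: Neutral hydrogenolysis removes both aryl benzyl ethers faster than it cleaves the ring benzylic C7–O bond, and no stereocentre is affected.

## Compound list

1 | 4-allyl-2,6-dimethoxyphenol | C=CCc1cc(OC)c(O)c(OC)c1 | starting material
2 | benzyl bromide | BrCc1ccccc1 | starting material
3 | 5-allyl-2-(benzyloxy)-1,3-dimethoxybenzene | C=CCc1cc(OC)c(OCc2ccccc2)c(OC)c1 | intermediate
4 | (R)-but-3-en-2-ol | C[C@@H](O)C=C | starting material
5 | (2R,3E)-5-[4-(benzyloxy)-3,5-dimethoxyphenyl]pent-3-en-2-ol | C[C@@H](O)/C=C/Cc1cc(OC)c(OCc2ccccc2)c(OC)c1 | intermediate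
6 | triethyl orthoacetate | CC(OCC)(OCC)OCC | starting material
7 | ethyl (3R,4E)-3-[4-(benzyloxy)-3,5-dimethoxybenzyl]hex-4-enoate | CCOC(=O)C[C@H](/C=C/C)Cc1cc(OC)c(OCc2ccccc2)c(OC)c1 | intermediate
8 | (R)-4-[4-(benzyloxy)-3,5-dimethoxybenzyl]dihydrofuran-2(3H)-one | O=C1C[C@@H](Cc2cc(OC)c(OCc3ccccc3)c(OC)c2)CO1 | intermediate
9 | 4-(benzyloxy)-3,5-dimethoxybenzaldehyde | O=Cc1cc(OC)c(OCc2ccccc2)c(OC)c1 | starting material
10 | (3S,4R)-3-{[4-(benzyloxy)-3,5-dimethoxyphenyl](hydroxy)methyl}-4-[4-(benzyloxy)-3,5-dimethoxybenzyl]dihydrofuran-2(3H)-one (carbinol epimers) | O=C1OC[C@H](Cc2cc(OC)c(OCc3ccccc3)c(OC)c2)[C@H]1C(O)c1cc(OC)c(OCc2ccccc2)c(OC)c1 | intermediate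
11 | (2R,3R)-2-{[4-(benzyloxy)-3,5-dimethoxyphenyl](hydroxy)methyl}-3-[4-(benzyloxy)-3,5-dimethoxybenzyl]butane-1,4-diol (carbinol epimers) | OC[C@H](Cc1cc(OC)c(OCc2ccccc2)c(OC)c1)[C@H](CO)C(O)c1cc(OC)c(OCc2ccccc2)c(OC)c1 | intermediate
12 | {(2S,3R,4R)-2-[4-(benzyloxy)-3,5-dimethoxyphenyl]-4-[4-(benzyloxy)-3,5-dimethoxybenzyl]tetrahydrofuran-3-yl}methanol | COc1cc(C[C@H]2CO[C@H](c3cc(OC)c(OCc4ccccc4)c(OC)c3)[C@H]2CO)cc(OC)c1OCc1ccccc1 | intermediate
13 | (+)-(7S,8R,8'R)-5,5'-dimethoxylariciresinol | COc1cc(C[C@H]2CO[C@H](c3cc(OC)c(O)c(OC)c3)[C@H]2CO)cc(OC)c1O | target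

## Summary

Total steps: 8. Longest linear sequence: 8.

Three steps most likely to fail:

1. **Step 2 (cross-metathesis).** Incomplete E selectivity or Ru–H isomerisation is the risk; any (R,Z)-5 rearranges to the enantiomeric ester and erodes ee. Fallback: make 5 without metathesis by Cu-mediated coupling of (R)-but-3-yn-2-ol with 4-(benzyloxy)-3,5-dimethoxybenzyl bromide, then Red-Al trans-reduction to geometrically pure (R,E)-5. Alternatively, a Z-selective Wittig from (S)-lactaldehyde gives (S,Z)-5, which rearranges to the same (R)-7.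

2. **Step 4 (ozonolysis/NaBH4/lactonisation).** Ozone may attack the trialkoxyarene or benzyl ether, and the transient α-chiral aldehyde may epimerise. Fallback: excise the propenyl terminus by OsO4/NMO dihydroxylation, then NaIO4 glycol cleavage with immediate NaBH4 reduction and lactonisation, so no ozone is used.

3. **Step 7 (cyclodehydration).** Ionisation of the hindered 4-benzyloxy-3,5-dimethoxybenzylic alcohol may be slow, and intramolecular Friedel–Crafts closure to an aryltetralin (lyoniresinol-type) may compete. Fallback: reverse the order, hydrogenolysing 11 first to the free bis-phenol triol and closing the ring through the p-quinone methide under near-neutral conditions (PPTS or brief warming), which gives 13 directly.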